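# Synthesis plan for CID5471610 (compound 24): copper-carbene desymmetrization of a prochiral dimethoxycyclohexadiene, then cyclopropane opening

Numbering used throughout: C1 and C5 are the bridgeheads (C1 beside the CMe2 carbon C8), C2–C3–C4 the trione bridge, C6 the CH2, C7 the prenylated CH, C9 the bridging ketone. Ring A is C1, C2, C3, C4, C5, C9; ring B is C1, C8, C7, C6, C5, C9. Prenyl means 3-methylbut-2-enyl. "Endo" at C7 means on the face of ring B turned towards the C2–C4 bridge.

## The problem

Compound 24 is a type B polyprenylated acylphloroglucinol: a bicyclo[3.3.1]nonane-2,4,9-trione in which ring A is a 3-benzoyl β-triketone and ring B a cyclohexanone sharing C1, C9 and C5 with it. Both bridgeheads are quaternary and prenylated, and C1 is bonded to the quaternary C8, so a bond between two fully substituted carbons has to be made at some point. Of the three stereocentres, C1 and C5 can exist in only one relative arrangement within the bicycle, so they must be set together by a single absolute decision. C7 is different: its prenyl group points endo, the more crowded and less stable orientation, so it cannot be reached by equilibration and must be imposed by the rigid bicycle on a reagent that delivers the last atom to C7 from the open exo face. The three trisubstituted prenyl alkenes rule out late hydrogenation, strong acid and unselective oxidants; the non-enolisable β-dicarbonyl arrays C2/C9 and C4/C9 are open to retro-Claisen cleavage by hydroxide or alkoxide; and the acidic, chelating acyl triketone is best kept masked as a methyl enol ether until the end. Early intermediates also carry enol ethers that do not survive aqueous acid. The feature that opens the route is that C1 sits between two oxygen-bearing carbons of ring A, C2 and C9. Ring A is therefore a masked 2-substituted resorcinol, and in the corresponding 1,5-dimethoxycyclohexa-1,4-diene C1 is a prochiral centre whose two enol ether arms (C2=C3 and C9=C5) are enantiotopic, while C8, C7 and C6 can hang from C1 as a diazoketone within reach of either arm.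

## Retrosynthesis

**Benzoyl group and enol last (24 ⇒ 23 ⇒ 20).** The C3–C(=O)Ph bond is cut and the triketone is written as its C2 methyl enol ether. Carrying the free acyl triketone earlier would expose an acidic, chelating function to bases, boranes and titanium reagents. In β-methoxy enone 20 ring A has exactly one acidic C–H left (C3–H), so acylation with benzoyl chloride 21 is regiospecific. The forward steps are a C3 lithiation–acylation and a non-hydrolytic O-demethylation.

**C5–prenyl bond (20 ⇒ 18 + 7).** This bond is cut after the bicycle exists. A C5 substituent placed before the key step would sit on one enol ether arm of the diene and destroy its prochirality. In 18 the bridgehead C5–H lies between the C4 and C9 carbonyls and is the most acidic C–H, so the forward reaction is a bridgehead metalation–alkylation with prenyl bromide 7. It needs the C4 carbonyl to be in place first.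

**C4 oxygen (18 ⇒ 17).** C4=O is taken back to CH2. Bringing this oxygen from the aromatic stage is not possible: a phloroglucinol-level arene would lose the extra methoxy group in the Birch reduction, and a dienone would deactivate the enol ethers towards the carbene. The forward step is an allylic C–H oxidation that must prefer the enol ether's allylic CH2 over the prenyl groups.

**C7 prenyl (17 ⇒ 14 + 15 ⇒ 13).** The prenyl group is cut between its CH2 and its vinyl carbon. The CH2 then becomes an exocyclic methylene on C7 (14), which goes back to the C7 ketone of 13. Methods that bring carbon to C7 last (alkylation, radical allylation) would attack from the exo face and give the exo isomer. Hydroboration of 14 instead delivers hydrogen last from the exo face and leaves the carbon arm endo. The forward steps need site-selective methylenation of C7 over C9, face-selective hydroboration and an sp3–sp2 coupling with 1-bromo-2-methylprop-1-ene 15.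

**Key disconnection, C5–C6 (13 ⇒ 12 ⇒ 11).** Cutting C5–C6, with transient re-formation of C6–C9, turns the three carbons of ring B into a side chain on C1 and leaves ring A as a symmetric cyclohexadiene. Neighbouring cuts (C1–C8, C5–C9) would each leave a chiral precursor. Diazoketone 11 has no stereocentre and no ring other than the diene. The forward reaction must choose one of two enantiotopic enol ethers, avoid the prenyl alkene, and open the cyclopropane 12 only at C6–C9.

**Side chain and C1 prenyl (11 ⇒ 9 ⇒ 6 + 7).** The C6–C7 bond is cut as acylation of diazomethane by acid 9. The C1–prenyl bond is cut as alkylation of the doubly allylic carbanion of diene acid 6. The alternative, prenylating the C1 bridgehead of the finished bicycle beside CMe2, would be far more hindered and would need a C2 carbonyl that the route keeps masked.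

**Dearomatisation and C1–C8 (6 ⇒ 5 ⇒ 4 ⇒ 1 + 2).** Diene 6 is the Birch product of aryl acid 5. The C1–C8 bond is cut as an aryl–enolate coupling between 2-bromo-1,3-dimethoxybenzene 1 and methyl isobutyrate 2. The vicinal quaternary pair is thus formed while C1 is still a flat aromatic carbon, the least demanding moment for it.

## Roads not taken

**Alternative 1:** The C1–C8 bond is cut as a ring-contracting Claisen rearrangement. The precursor is the fused dihydropyran A2, in which the enol oxygen on C9 is tied through a CH2 to C7 and C7 carries an exocyclic isopropylidene. On heating, the allyl vinyl ether C1=C9–O–CH2–C7=C8 would shift to form C1–C8 and give the 7-methylene benzoyl trione A1.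
- Merits: the hardest bond is made intramolecularly, C5 transfers its configuration to C1, and A1 already carries the benzoyl group and both bridgehead prenyls.
- Weak points: A2 is a dearomatised acylphloroglucinol whose C5 stereocentre needs its own asymmetric synthesis and a regioselective O-alkylation. The shift must close a bridged ring through a boat-like transition state between a tetrasubstituted enol carbon and a fully substituted alkene terminus, so high temperatures and competing ionisation or ene pathways are likely. The C7 prenyl would then have to be built by hydroboration in the presence of the free, acidic triketone.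
- Comparison: after its key step this road is shorter than the chosen one and needs no late oxidation or bridgehead alkylation. The chosen plan sets against it an achiral precursor, a catalytic source of absolute configuration, and hydroboration on a masked, non-acidic substrate (14).

**Alternative 2:** C5–C9 and C6–C7 are cut together. The precursor is cyclobutanone A4 (C9, C1, C8, C7 in the four-membered ring) with a tethered methylene ketone C5=C6. A monovalent rhodium catalyst with a transient aminopyridine directing group would insert into C9–C7, take up the alkene and close rings A and B at once, giving A3, which is identical with 20.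
- Merits: two rings and two bonds in one step with every prenyl and the gem-dimethyl group in place, and only benzoylation and demethylation remain. On step count after the key step this is clearly the best of the four.
- Weak points: A4 is a pentasubstituted cyclobutanone with the C1 and C7 stereocentres already set, which is a problem nearly as hard as the target. The inserting alkene is 1,1-disubstituted and electron-poor and must create the quaternary C5. The hot rhodium conditions meet three prenyl alkenes that can coordinate or isomerise, and decarbonylation and loss of the C7 configuration by β-hydride elimination are open side paths.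
- Comparison: the chosen plan pays six steps after its key step but starts from a precursor (11) without any stereocentre, and its key step belongs to an established reaction class.

**Alternative 3:** C5–C6 and C1–C8 are cut back to the achiral aromatic A6 (clusiaphenone B) and the enal A7. Under a cinchona-derived quaternary ammonium phase-transfer catalyst and hydroxide base, C-alkylation with loss of acetate and intramolecular Michael addition would close ring B and give the endo C7 aldehyde A5.
- Merits: this is the shortest route of all. A6 is a short-step aromatic, and one flask makes ring B, both bridgeheads and C7 with benzoyl and two prenyls already present. Absolute configuration comes from an inexpensive organocatalyst.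
- Weak points: the catalyst must distinguish two enantiotopic faces at each prenyl-bearing ring carbon of a delocalised phloroglucinolate through a loose ion pair. C7 in A5 is α to an aldehyde and epimerisable, and the target needs the less stable endo orientation, which must be formed kinetically and then carried through several steps. Turning CHO into prenyl is a deoxygenative chain extension of three to four steps on the free triketone.
- Comparison: for the racemate or the exo (C7-epimeric) series this road would be preferable, being roughly half as long. For this diastereomer the chosen plan offers a C7 centre fixed irreversibly on a non-epimerisable CH2 arm and an enantio-determining step on a rigid, two-point-bound substrate.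

Key step: step 6

Assumptions:
- The bis(oxazoline) enantiomer is chosen by trial so as to direct the carbene to the enol ether that gives 13 as drawn.
- 24 is a set of rapidly equilibrating enol tautomers and is drawn as the exocyclic enol.

## Route

Step 1
Reactants: 1 2-bromo-1,3-dimethoxybenzene; 2 methyl isobutyrate (methyl 2-methylpropanoate)
Product: 4 methyl 2-(2,6-dimethoxyphenyl)-2-methylpropanoate, via lithium enolate of methyl isobutyrate 3 (not isolated)
Conditions: LiNCy2 (from Cy2NH, n-BuLi), toluene, 0 °C → rt; then 1, Pd(dba)2 (2 mol %), P(t-Bu)3 (2 mol %), rt → 60 °C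
Reagents that add atoms: lithium dicyclohexylamide, [Li+].[N-](C1CCCCC1)C1CCCCC1 (its lithium stays only in 3)
Why: Palladium-catalysed α-arylation of an ester enolate; the isobutyrate enolate cannot be arylated twice, and the bulky electron-rich phosphine supports oxidative addition to the hindered, electron-rich bromide and reductive elimination to the quaternary benzylic carbon.

Step 2
Reactants: 4 methyl 2-(2,6-dimethoxyphenyl)-2-methylpropanoate
Product: 5 2-(2,6-dimethoxyphenyl)-2-methylpropanoic acid
Conditions: KOH, DMSO/H2O, 110 °C; then aq HCl
Reagents that add atoms: potassium hydroxide, [K+].[OH-]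
Why: Saponification of a hindered ester, driven by poorly solvated hydroxide in DMSO; the aryl methyl ethers are inert to hydroxide.

Step 3
Reactants: 5 2-(2,6-dimethoxyphenyl)-2-methylpropanoic acid
Product: 6 2-(2,6-dimethoxycyclohexa-2,5-dien-1-yl)-2-methylpropanoic acid
Conditions: Li, NH3(l), THF, t-BuOH, −78 → −33 °C; NH4Cl; extraction from cold pH 6 phosphate buffer
Reagents that add atoms: none
Why: Birch reduction; the methoxy groups stay on the remaining double bonds, so hydrogen is added at C1 and C4 to give the symmetric 1,5-dimethoxy-1,4-diene, and the carboxylate is inert to the dissolving metal.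

Step 4
Reactants: 6 2-(2,6-dimethoxycyclohexa-2,5-dien-1-yl)-2-methylpropanoic acid; 7 prenyl bromide (1-bromo-3-methylbut-2-ene)
Product: 9 2-[2,6-dimethoxy-1-(3-methylbut-2-enyl)cyclohexa-2,5-dien-1-yl]-2-methylpropanoic acid, via C1-lithiated lithium carboxylate 8 (not isolated)
Conditions: t-BuLi (2.3 equiv), THF/HMPA, −78 → −40 °C; 7, −78 °C; cold pH 6 buffer
Reagents that add atoms: prenyl bromide (7), CC(C)=CCBr; tert-butyllithium, [Li]C(C)(C)C (its lithium stays only in 8)
Why: Alkylation of a doubly allylic (pentadienyl) carbanion; after carboxylate formation the second equivalent of base removes the C1–H flanked by both enol ethers, with lithium held by the two methoxy groups, and cyclohexadienyl anions alkylate at the central carbon, here with an unhindered primary allylic bromide.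

Step 5
Reactants: 9 2-[2,6-dimethoxy-1-(3-methylbut-2-enyl)cyclohexa-2,5-dien-1-yl]-2-methylpropanoic acid
Product: 11 1-diazo-3-[2,6-dimethoxy-1-(3-methylbut-2-enyl)cyclohexa-2,5-dien-1-yl]-3-methylbutan-2-one, via mixed carboxylic methanesulfonic anhydride 10 (not isolated)
Conditions: MsCl (1.2 equiv), Et3N, THF, −10 °C; then CH2N2, Et2O, 0 °C → rt
Reagents that add atoms: diazomethane, C=[N+]=[N-]; methanesulfonyl chloride, CS(=O)(=O)Cl (its atoms stay only in 10)
Why: Acylation of diazomethane by an activated acid (first stage of the Arndt–Eistert sequence); the acyl mesylate forms under basic conditions that spare the enol ethers, has no α-hydrogen for ketene formation and is reactive enough for a neopentyl-type carbonyl.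

Step 6
Reactants: 11 1-diazo-3-[2,6-dimethoxy-1-(3-methylbut-2-enyl)cyclohexa-2,5-dien-1-yl]-3-methylbutan-2-one
Product: 13 2-methoxy-8,8-dimethyl-1-(3-methylbut-2-enyl)bicyclo[3.3.1]non-2-ene-7,9-dione (C1 and C5 as in 24), via methoxycyclopropyl ketone 12 (not isolated)
Conditions: (CuOTf)2·C6H6 (5 mol %), t-Bu-box (12 mol %, the enantiomer that delivers 13), toluene, rt, slow addition of 11; then THF, 1 M aq HCl, 0 °C
Reagents that add atoms: water, O
Why: The monovalent copper–bis(oxazoline) complex turns 11 into an electrophilic copper carbene at C6, which adds across the C9=C5 enol ether to give the donor–acceptor cyclopropane 12; protonation of the C7 carbonyl then lets the C9 methoxy lone pair push the C6–C9 bond open, and water converts the C9 oxocarbenium ion into the ketone with loss of methanol. The closest known reaction type is the catalytic asymmetric intramolecular cyclopropanation of α-diazo ketones onto enol ethers, followed by acid opening of 2-alkoxycyclopropyl ketones. The carbene closes the five-membered ring C1–C8–C7–C6–C9 and the three-membered ring C5–C6–C9 in one [2+1] addition (a bicyclo[3.1.0]hexanone), and cleavage of the shared C6–C9 bond merges them into six-membered ring B, so the bridged ring arises by ring expansion. C1 and C5 are set together: the tether can reach only the ring face it sits on, so the only choice is which enantiotopic enol ether reacts, and the C2-symmetric ligand on copper decides that; C6 and C9 of 12 are transient stereocentres and vanish on opening. The enol ether should outcompete the prenyl alkene because it is more nucleophilic and is reached through a five-membered instead of a six-membered ring. Only C6–C9 joins the donor carbon to the acceptor-bearing carbon, which fixes the regiochemistry of opening. The C2 enol ether should survive the short, cold acid treatment because its C-protonation would place an oxocarbenium ion beside quaternary C1 and β to the new C9 carbonyl.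

Step 7
Reactants: 13 2-methoxy-8,8-dimethyl-1-(3-methylbut-2-enyl)bicyclo[3.3.1]non-2-ene-7,9-dione
Product: 14 2-methoxy-8,8-dimethyl-7-methylidene-1-(3-methylbut-2-enyl)bicyclo[3.3.1]non-2-en-9-one
Conditions: Cp2TiMe2 (2–3 equiv), toluene/THF, 70 °C, dark
Reagents that add atoms: dimethyltitanocene Cp2TiMe2, C[Ti](C)(C1C=CC=C1)C1C=CC=C1
Why: Carbonyl methylenation by the titanium methylidene formed thermally from Cp2TiMe2, a non-basic reagent suited to hindered enolisable ketones; the C7 ketone has a CH2 on one side and is more accessible than the C9 carbonyl locked between a quaternary and a tertiary bridgehead.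

Step 8
Reactants: 14 2-methoxy-8,8-dimethyl-7-methylidene-1-(3-methylbut-2-enyl)bicyclo[3.3.1]non-2-en-9-one; 15 1-bromo-2-methylprop-1-ene
Product: 17 2-methoxy-8,8-dimethyl-1,7-bis(3-methylbut-2-enyl)bicyclo[3.3.1]non-2-en-9-one (7-prenyl endo), via B-alkyl-9-BBN borane 16 (not isolated)
Conditions: 9-BBN, THF, 0 → 40 °C; then 15, Pd(dppf)Cl2 (10 mol %), AsPh3, Cs2CO3, DMF/H2O, 50 °C
Reagents that add atoms: 1-bromo-2-methylprop-1-ene (15), CC(C)=CBr; 9-BBN, B1C2CCCC1CCC2 (its boron stays only in 16)
Why: Hydroboration followed by B-alkyl Suzuki–Miyaura coupling; 9-BBN selects the 1,1-disubstituted alkene over the trisubstituted prenyl and enol ether double bonds and approaches from the exo face because the endo face is covered by the C2–C4 bridge. Hydrogen therefore reaches C7 from outside and the CH2–B arm, which becomes the prenyl group, points endo; this sets C7.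

Step 9
Reactants: 17 2-methoxy-8,8-dimethyl-1,7-bis(3-methylbut-2-enyl)bicyclo[3.3.1]non-2-en-9-one
Product: 18 2-methoxy-8,8-dimethyl-1,7-bis(3-methylbut-2-enyl)bicyclo[3.3.1]non-2-ene-4,9-dione
Conditions: Pd(OH)2/C (cat.), t-BuOOH, Cs2CO3, CH2Cl2, 4 °C
Reagents that add atoms: tert-butyl hydroperoxide, CC(C)(C)OO
Why: Radical allylic C–H oxidation with t-BuOOH and a palladium catalyst; hydrogen abstraction should be fastest at C4, whose radical is stabilised as a 1-methoxyallyl system, and the product is the β-methoxy enone (vinylogous ester) of ring A.

Step 10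
Reactants: 18 2-methoxy-8,8-dimethyl-1,7-bis(3-methylbut-2-enyl)bicyclo[3.3.1]non-2-ene-4,9-dione; 7 prenyl bromide
Product: 20 2-methoxy-8,8-dimethyl-1,5,7-tris(3-methylbut-2-enyl)bicyclo[3.3.1]non-2-ene-4,9-dione, via C5-lithiated enone 19 (not isolated)
Conditions: LDA, THF, −78 °C; 7, −78 → 0 °C
Reagents that add atoms: prenyl bromide (7), CC(C)=CCBr; lithium diisopropylamide, [Li+].CC(C)[N-]C(C)C (its lithium stays only in 19)
Why: Bridgehead metalation–alkylation of a bicyclo[3.3.1]nonane β-methoxy enone; C5–H lies between the C4 and C9 carbonyls and is removed by LDA, and the pyramidal bridgehead carbanion is alkylated with retention, the only outcome the bicycle allows.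

Step 11
Reactants: 20 2-methoxy-8,8-dimethyl-1,5,7-tris(3-methylbut-2-enyl)bicyclo[3.3.1]non-2-ene-4,9-dione; 21 benzoyl chloride
Product: 23 3-benzoyl-2-methoxy-8,8-dimethyl-1,5,7-tris(3-methylbut-2-enyl)bicyclo[3.3.1]non-2-ene-4,9-dione, via C3-lithiated enone 22 (not isolated)
Conditions: LiTMP (from TMP, n-BuLi), THF, −78 °C; 21, −78 °C → rt
Reagents that add atoms: benzoyl chloride (21), O=C(Cl)c1ccccc1; lithium 2,2,6,6-tetramethylpiperidide, [Li+].CC1(C)CCCC(C)(C)[N-]1 (its lithium stays only in 22)
Why: α-Lithiation of the β-methoxy enone at C3, the only acidic C–H left (sp2, between the C4 carbonyl and the C2 methoxy group), followed by C-acylation with benzoyl chloride.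

Step 12
Reactants: 23 3-benzoyl-2-methoxy-8,8-dimethyl-1,5,7-tris(3-methylbut-2-enyl)bicyclo[3.3.1]non-2-ene-4,9-dione
Product: 24 3-[hydroxy(phenyl)methylidene]-8,8-dimethyl-1,5,7-tris(3-methylbut-2-enyl)bicyclo[3.3.1]nonane-2,4,9-trione (7-prenyl endo; the target)
Conditions: LiCl, DMSO, 120 °C; then dilute aq HCl
Reagents that add atoms: none
Why: SN2 demethylation of the vinylogous methyl ester by chloride, with the acyl triketone enolate as leaving group; the conditions are non-hydrolytic, so the retro-Claisen-prone β-dicarbonyl arrays never meet hydroxide, and protonation gives the enolised benzoyl triketone.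

## Compound list

1 | 2-bromo-1,3-dimethoxybenzene | COc1cccc(OC)c1Br | starting material
2 | methyl isobutyrate | COC(=O)C(C)C | starting material
3 | lithium 1-methoxy-2-methylprop-1-en-1-olate (lithium enolate of 2) | COC([O-])=C(C)C.[Li+] | intermediate
4 | methyl 2-(2,6-dimethoxyphenyl)-2-methylpropanoate | COC(=O)C(C)(C)c1c(OC)cccc1OC | intermediate
5 | 2-(2,6-dimethoxyphenyl)-2-methylpropanoic acid | OC(=O)C(C)(C)c1c(OC)cccc1OC | intermediate
6 | 2-(2,6-dimethoxycyclohexa-2,5-dien-1-yl)-2-methylpropanoic acid | OC(=O)C(C)(C)C1C(OC)=CCC=C1OC | intermediate
7 | prenyl bromide (1-bromo-3-methylbut-2-ene) | CC(C)=CCBr | starting material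
8 | dilithium salt of 6, lithiated at ring C1 (carboxylate and pentadienyl anion) | [Li+].[Li+].[O-]C(=O)C(C)(C)[C-]1C(OC)=CCC=C1OC | intermediate
9 | 2-[2,6-dimethoxy-1-(3-methylbut-2-enyl)cyclohexa-2,5-dien-1-yl]-2-methylpropanoic acid | CC(C)=CCC1(C(C)(C)C(=O)O)C(OC)=CCC=C1OC | intermediate
10 | mixed anhydride of 9 with methanesulfonic acid (acyl mesylate) | CC(C)=CCC1(C(C)(C)C(=O)OS(C)(=O)=O)C(OC)=CCC=C1OC | intermediate
11 | 1-diazo-3-[2,6-dimethoxy-1-(3-methylbut-2-enyl)cyclohexa-2,5-dien-1-yl]-3-methylbutan-2-one | CC(C)=CCC1(C(C)(C)C(=O)C=[N+]=[N-])C(OC)=CCC=C1OC | intermediate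
12 | donor–acceptor cyclopropane: C5–C6–C9 three-membered ring with OMe on C9, cis-fused to the cyclopentanone C1–C8–C7–C6–C9 and to the 2-methoxycyclohexene ring A; C1 prenyl, C8 gem-dimethyl | COC1=CC[C@@H]2[C@@H]3C(=O)C(C)(C)[C@@]1(CC=C(C)C)[C@]23OC | intermediate
13 | 2-methoxy-8,8-dimethyl-1-(3-methylbut-2-enyl)bicyclo[3.3.1]non-2-ene-7,9-dione, C1 and C5 as in 24 | O=C1C[C@H]2CC=C(OC)[C@](CC=C(C)C)(C2=O)C1(C)C | intermediate
14 | 2-methoxy-8,8-dimethyl-7-methylidene-1-(3-methylbut-2-enyl)bicyclo[3.3.1]non-2-en-9-one | C=C1C[C@H]2CC=C(OC)[C@](CC=C(C)C)(C2=O)C1(C)C | intermediate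
15 | 1-bromo-2-methylprop-1-ene | CC(C)=CBr | starting material
16 | 7-endo-[(9-borabicyclo[3.3.1]nonan-9-yl)methyl]-2-methoxy-8,8-dimethyl-1-(3-methylbut-2-enyl)bicyclo[3.3.1]non-2-en-9-one | C1CC2CCCC(C1)B2C[C@H]3C[C@H]4CC=C(OC)[C@](CC=C(C)C)(C4=O)C3(C)C | intermediate
17 | 2-methoxy-8,8-dimethyl-1,7-bis(3-methylbut-2-enyl)bicyclo[3.3.1]non-2-en-9-one, 7-prenyl endo | CC(C)=CC[C@H]1C[C@H]2CC=C(OC)[C@](CC=C(C)C)(C2=O)C1(C)C | intermediate
18 | 2-methoxy-8,8-dimethyl-1,7-bis(3-methylbut-2-enyl)bicyclo[3.3.1]non-2-ene-4,9-dione, 7-prenyl endo | CC(C)=CC[C@H]1C[C@H]2C(=O)C=C(OC)[C@](CC=C(C)C)(C2=O)C1(C)C | intermediate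
19 | 5-lithio derivative of 18 (bridgehead carbanion/enolate) | CC(C)=CC[C@H]1C[C@@]2([Li])C(=O)C=C(OC)[C@](CC=C(C)C)(C2=O)C1(C)C | intermediate
20 | 2-methoxy-8,8-dimethyl-1,5,7-tris(3-methylbut-2-enyl)bicyclo[3.3.1]non-2-ene-4,9-dione, 7-prenyl endo | CC(C)=CC[C@H]1C[C@@]2(CC=C(C)C)C(=O)C=C(OC)[C@](CC=C(C)C)(C2=O)C1(C)C | intermediate
21 | benzoyl chloride | O=C(Cl)c1ccccc1 | starting material
22 | 3-lithio derivative of 20 | CC(C)=CC[C@H]1C[C@@]2(CC=C(C)C)C(=O)C([Li])=C(OC)[C@](CC=C(C)C)(C2=O)C1(C)C | intermediate
23 | 3-benzoyl-2-methoxy-8,8-dimethyl-1,5,7-tris(3-methylbut-2-enyl)bicyclo[3.3.1]non-2-ene-4,9-dione, 7-prenyl endo | CC(C)=CC[C@H]1C[C@@]2(CC=C(C)C)C(=O)C(C(=O)c3ccccc3)=C(OC)[C@](CC=C(C)C)(C2=O)C1(C)C | intermediate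
24 | 3-[hydroxy(phenyl)methylidene]-8,8-dimethyl-1,5,7-tris(3-methylbut-2-enyl)bicyclo[3.3.1]nonane-2,4,9-trione, 7-prenyl endo (CID5471610) | CC(C)=CC[C@H]1C[C@@]2(CC=C(C)C)C(=O)/C(=C(/O)c3ccccc3)C(=O)[C@](CC=C(C)C)(C2=O)C1(C)C | target

## Step count and least certain steps

Total: 12 steps. Longest linear sequence: 12 steps (1 → 24).

**Step 6 (key step).** The most likely failure is incomplete discrimination between the two enantiotopic enol ethers. The diazoketone carbene binds the catalyst through one point only, and the differentiating groups are three bonds from the metal. Carbene leakage to the prenyl alkene and over-hydrolysis of the C2 enol ether during opening are secondary risks. The fallback changes the carbene class to a two-point-binding α-diazo-β-keto sulfone. It sets out from 9: the mixed anhydride 10, generated as in step 5, is intercepted with two equivalents of lithiated methyl phenyl sulfone to give the β-keto sulfone F1. Diazo transfer (4-acetamidobenzenesulfonyl azide, Et3N) gives the α-diazo-β-keto sulfone F2. The same copper–bis(oxazoline) cyclopropanation, with ligand of the appropriate hand, gives the sulfonyl cyclopropane F3, and acid opening gives the 6-phenylsulfonyl diketone F4. Reductive desulfonylation with SmI2 (THF/MeOH, −78 °C) returns to the route at 13.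

**Step 4.** The most likely failure is incomplete metalation of the tertiary C1–H beside the bulky side chain. Alkylation of the pentadienyl anion at its ring terminus (C3) instead of the congested centre, or consumption of t-BuLi by the carboxylate, could follow. The fallback carries the side chain as an alkoxide, which is inert to the base, and restores the acid by oxidation. It sets out from 4: LiAlH4 reduction gives 2-(2,6-dimethoxyphenyl)-2-methylpropan-1-ol F5, and Birch reduction gives the diene alcohol F6. Double deprotonation with t-BuLi and alkylation with 7 gives the prenylated diene alcohol F7. Parikh–Doering oxidation gives the aldehyde F8, and oxidation with Ag2O in aqueous NaOH returns to the route at 9 without exposing the enol ethers to acid.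

**Step 9.** The most likely failure is hydrogen abstraction from the allylic positions of the prenyl groups competing with abstraction at C4, especially at the C7 prenyl, whose CH2 is less shielded than the neopentyl CH2 of the C1 prenyl. The fallback changes the order of events, so that the oxidation meets only the C1 prenyl and no exocyclic alkene. It sets out from 13: the same Pd(OH)2/C–t-BuOOH oxidation gives the 2-methoxy-4,7,9-trione F9. Methylenation of the C7 ketone with Cp2TiMe2 gives F10, the vinylogous ester carbonyl being the least electrophilic of the three. Hydroboration with 9-BBN to the borane F11 and coupling with 15 as in step 8 returns to the route at 18.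

**Step 8.** The most likely failure is slow transmetalation of the β-branched alkylborane next to quaternary C8, which lets protodeboronation and reduction of the C9 ketone by excess borane compete. Erosion of the exo-face preference by the axial C8 methyl group is the second risk. The fallback replaces the palladium coupling with a copper-mediated sp3 coupling and offers a separation point for C7 epimers. It sets out from 14: hydroboration as before and oxidative work-up (NaOH, H2O2) give the endo primary alcohol F12, and PPh3/I2/imidazole gives the iodide F13. Li2CuCl4-catalysed coupling with (2-methylprop-1-enyl)magnesium bromide at low temperature returns to the route at 17.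

**Step 1.** The most likely failure is slow reductive elimination to a quaternary carbon flanked by two ortho-methoxy groups, leading to hydrodehalogenation of 1. The fallback forms the quaternary centre by alkylation instead of arylation. It sets out from 1: palladium-catalysed arylation of the unhindered lithium enolate of tert-butyl acetate gives tert-butyl 2-(2,6-dimethoxyphenyl)acetate F14. Exhaustive methylation (KOt-Bu or LDA, MeI, twice) gives tert-butyl 2-(2,6-dimethoxyphenyl)-2-methylpropanoate F15, and CF3CO2H in CH2Cl2 returns to the route at 5.

## Further compounds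

F1 | step 6 | 3-[2,6-dimethoxy-1-(3-methylbut-2-enyl)cyclohexa-2,5-dien-1-yl]-3-methyl-1-(phenylsulfonyl)butan-2-one | CC(C)=CCC1(C(C)(C)C(=O)CS(=O)(=O)c2ccccc2)C(OC)=CCC=C1OC
F2 | step 6 | 1-diazo-3-[2,6-dimethoxy-1-(3-methylbut-2-enyl)cyclohexa-2,5-dien-1-yl]-3-methyl-1-(phenylsulfonyl)butan-2-one | CC(C)=CCC1(C(C)(C)C(=O)C(=[N+]=[N-])S(=O)(=O)c2ccccc2)C(OC)=CCC=C1OC
F3 | step 6 | 6-phenylsulfonyl analogue of cyclopropane 12 | COC1=CC[C@@H]2[C@]3(S(=O)(=O)c4ccccc4)C(=O)C(C)(C)[C@@]1(CC=C(C)C)[C@]23OC
F4 | step 6 | 2-methoxy-8,8-dimethyl-1-(3-methylbut-2-enyl)-6-(phenylsulfonyl)bicyclo[3.3.1]non-2-ene-7,9-dione | O=C1C(S(=O)(=O)c3ccccc3)[C@H]2CC=C(OC)[C@](CC=C(C)C)(C2=O)C1(C)C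
F5 | step 4 | 2-(2,6-dimethoxyphenyl)-2-methylpropan-1-ol | OCC(C)(C)c1c(OC)cccc1OC
F6 | step 4 | 2-(2,6-dimethoxycyclohexa-2,5-dien-1-yl)-2-methylpropan-1-ol | OCC(C)(C)C1C(OC)=CCC=C1OC
F7 | step 4 | 2-[2,6-dimethoxy-1-(3-methylbut-2-enyl)cyclohexa-2,5-dien-1-yl]-2-methylpropan-1-ol | CC(C)=CCC1(C(C)(C)CO)C(OC)=CCC=C1OC
F8 | step 4 | 2-[2,6-dimethoxy-1-(3-methylbut-2-enyl)cyclohexa-2,5-dien-1-yl]-2-methylpropanal | CC(C)=CCC1(C(C)(C)C=O)C(OC)=CCC=C1OC
F9 | step 9 | 2-methoxy-8,8-dimethyl-1-(3-methylbut-2-enyl)bicyclo[3.3.1]non-2-ene-4,7,9-trione | O=C1C[C@H]2C(=O)C=C(OC)[C@](CC=C(C)C)(C2=O)C1(C)C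
F10 | step 9 | 2-methoxy-8,8-dimethyl-7-methylidene-1-(3-methylbut-2-enyl)bicyclo[3.3.1]non-2-ene-4,9-dione | C=C1C[C@H]2C(=O)C=C(OC)[C@](CC=C(C)C)(C2=O)C1(C)C
F11 | step 9 | 7-endo-[(9-borabicyclo[3.3.1]nonan-9-yl)methyl]-2-methoxy-8,8-dimethyl-1-(3-methylbut-2-enyl)bicyclo[3.3.1]non-2-ene-4,9-dione | C1CC2CCCC(C1)B2C[C@H]3C[C@H]4C(=O)C=C(OC)[C@](CC=C(C)C)(C4=O)C3(C)C
F12 | step 8 | 7-endo-(hydroxymethyl)-2-methoxy-8,8-dimethyl-1-(3-methylbut-2-enyl)bicyclo[3.3.1]non-2-en-9-one | OC[C@H]1C[C@H]2CC=C(OC)[C@](CC=C(C)C)(C2=O)C1(C)C
F13 | step 8 | 7-endo-(iodomethyl)-2-methoxy-8,8-dimethyl-1-(3-methylbut-2-enyl)bicyclo[3.3.1]non-2-en-9-one | IC[C@H]1C[C@H]2CC=C(OC)[C@](CC=C(C)C)(C2=O)C1(C)C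
F14 | step 1 | tert-butyl 2-(2,6-dimethoxyphenyl)acetate | CC(C)(C)OC(=O)Cc1c(OC)cccc1OC
F15 | step 1 | tert-butyl 2-(2,6-dimethoxyphenyl)-2-methylpropanoate | CC(C)(C)OC(=O)C(C)(C)c1c(OC)cccc1OC
A1 | alternative 1 | 7-methylene bicyclic benzoyl trione | C=C1C[C@@]2(CC=C(C)C)C(=O)/C(=C(/O)c3ccccc3)C(=O)[C@](CC=C(C)C)(C2=O)C1(C)C
A2 | alternative 1 | fused dihydropyran with the allyl vinyl ether C1=C9–O–CH2–C7=C8Me2 | CC(C)=C1C[C@@]2(CC=C(C)C)C(=O)C(C(=O)c3ccccc3)=C(O)C(CC=C(C)C)=C2OC1
A3 | alternative 2 | triprenyl bicyclic methyl enol ether (identical with 20) | CC(C)=CC[C@H]1C[C@@]2(CC=C(C)C)C(=O)C=C(OC)[C@](CC=C(C)C)(C2=O)C1(C)C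
A4 | alternative 2 | cyclobutanone with tethered methylene ketone | CC(C)=CC[C@H]1C(=O)[C@@](CC=C(C)C)(/C(OC)=C\C(=O)C(=C)CC=C(C)C)C1(C)C
A5 | alternative 3 | bicyclic benzoyl trione with endo C7 aldehyde | O=C[C@H]1C[C@@]2(CC=C(C)C)C(=O)/C(=C(/O)c3ccccc3)C(=O)[C@](CC=C(C)C)(C2=O)C1(C)C
A6 | alternative 3 | clusiaphenone B | CC(C)=CCc1c(O)c(CC=C(C)C)c(O)c(C(=O)c2ccccc2)c1O
A7 | alternative 3 | 2-(acetoxymethyl)-3-methylbut-2-enal | CC(=O)OCC(C=O)=C(C)C
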